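The target in the amber run does not stand still: it falls from 39.8 % at 0.667 min to 10.6 % at 8.00 min, and the quick number asked for can be built on that fall.

in all of them: starting material 0.050 M
- amber: coupling partner 0.20 M; run made earlier
- zeta: coupling partner 0.0650 M; time 8.0 min
- delta: coupling partner 0.130 M; time 8.0 min
- beta: coupling partner 0.260 M; time 8.0 min

amber run (percent of the starting material charged)

| time / min | target / % | starting material / % |
|---|---|---|
| 0.667 | 39.8 | 14.1 |
| 1.33 | 34.0 | 11.0 |
| 2.50 | 26.5 | 4.7 |
| 4.00 | 18.7 | 4.6 |
| 8.00 | 10.6 | 2.9 |

(standard deviation of a reading: 1 percentage point)

1. which of the two there is more of at the end, zeta (target / side product)
2. which of the two there is more of at the end, delta (target / side product)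
3. which of the two there is more of at the end, beta (target / side product)
4. target at the end, in percent of the starting material charged, zeta
5. target at the end, in percent of the starting material charged, delta
6. target at the end, in percent of the starting material charged, beta

Taken as second order in target, the amber fall is reckoned through the reciprocal of [target]. That reciprocal stands at 50.3 L mol⁻¹ at the first amber reading, and the first and last readings give 18.9 L mol⁻¹ min⁻¹ for its rise per minute, the drain constant, an apparent second-order rate constant. It is a chord through readings with a scatter of 1 percentage point, not a fitted line. Over the amber run the drain adds 138 L mol⁻¹, more than the early term, so the early amount can be treated as a correction to the drain.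

Partner may well shift the early target, but with half or twice the amber value, and the same drain, the target in zeta, delta or beta at 8.0 min comes to 8.37 % or 12.2 % of the charge. The reckoning here therefore commits to about 10.6 % for zeta, delta and beta alike, with side product ahead, on the assumption that the 86.5 % of the amber charge unaccounted at its last reading, which stands above its target, has gone to side product.

The forecast sent over as a hunch agrees on the side product, naming side product for zeta, side product for delta and side product for beta, but differs from this reckoning on the target, with a wide spread: 1.8 %, 5.1 % and 15 % in the same order. Its ground is that "More partner should therefore protect the material by lowering free starting material".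

The flasks give 13.2 %, 11.5 % and 10.1 % of target for zeta, delta and beta, with side product at 69.6 %, 83.2 % and 87.1 %, and beta, charged with the most partner, ends with less target than zeta.

    starting material + coupling partner ⇌ intermediate (K = 13.0 L mol⁻¹, k = 9.90 L mol⁻¹ s⁻¹)
    intermediate ⇌ target + by-product (K = 0.0280 M, k = 0.0610 s⁻¹)
    target + by-product → side product (k = 0.690 L mol⁻¹ s⁻¹)

Carried on from the 19.1 % of target in beta at 4.00 min, the drain constant gives 11.1 % at 8.0 min, against 10.1 % in beta. The neighbour is beta charged with 0.20 M of starting material, its partner and time unchanged. Keeping the early share of target from amber, the early term shrinks with the charge, the drain term stands as before, and the reckoning gives 3.31 % of that charge. The neighbour ends 1.6 points higher, with target at 4.90 % and side product at 90.6 %.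

(Readings and results stem from a simulated flask with made-up constants; the scatter is artificial.)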